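**Retrosynthetic overview**

1. Target ⇐ desilylation and Mitsunobu inversion/angeloylation at C8 of an 8‑epi macrocyclic α‑methylene lactone.
2. Key disconnection C6–C7, made as the ring closure: Cr(II) reduces a 2‑(bromomethyl)enoate to a 2‑carboxyallyl metal (ester homoenolate equivalent) whose C7 adds to the C6 aldehyde. This closes the 10‑membered carbocycle and the cis γ‑lactone and sets C6 and C7.
3. The C7=C11 unit ⇐ C7 aldehyde (sugar C5) + methyl propiolate; the furanone ⇐ Au cyclisation of an α′‑hydroxy ynone ⇐ acetylide + 2‑C‑methyl‑D‑ribonolactone (supplies C1, C10, C14, C9, C8, C7).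
4. Alkyne C2–C6 ⇐ Marshall propargylation of 2,2‑dimethoxyacetaldehyde with (R)‑butynyl mesylate (sets C4, C5).
5. Ring order: furanone (oxygen bridge) first, then carbocycle and lactone together in the key step.

Assumption: germacrane‑type locants are used (C1 furanone C=O, C2 furanone CH, C3 furanone O–C=, C4 CH–CH3, C5 CH–OH, C6 lactone O–CH, C7 ring‑fusion CH, C8 CH–OAng, C9 CH–OH, C10 quaternary C–O, C11/C12/C13 lactone C=, C=O, =CH2); the target is then 4R,5S,6R,7S,8S,9R,10R.

**Route**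

Step 1
Reactants: 1 2‑C‑methyl‑D‑ribono‑1,4‑lactone
Product: 3 3‑O‑TBS‑5‑O‑TES‑2‑C‑methyl‑D‑ribono‑1,4‑lactone, via 5‑O‑TES lactone 2 (not isolated)
Conditions: TESCl (1.05 equiv), imidazole, CH2Cl2, −20 °C; then 2,6‑lutidine, TBSOTf (1.2 equiv), −78 → 0 °C
Reagents that add atoms: TESCl CC[Si](Cl)(CC)CC; TBSOTf CC(C)(C)[Si](C)(C)OS(=O)(=O)C(F)(F)F
Why: Chemoselective silyl ether formation: the primary OH takes the small TES group first, the hindered secondary OH then takes TBS from the triflate, and the tertiary OH (future furanone oxygen) stays free; C10, C9 and the D‑ribo C8 come unchanged from the sugar.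

Step 2
Reactants: 4 (R)‑but‑3‑yn‑2‑ol
Product: 5 (R)‑but‑3‑yn‑2‑yl methanesulfonate
Conditions: MsCl, Et3N, CH2Cl2, −78 → 0 °C
Reagents that add atoms: MsCl CS(Cl)(=O)=O
Why: O‑sulfonylation (mesylation) with retention gives the propargylic electrophile for the Marshall reagent.

Step 3
Reactants: 5 (R)‑but‑3‑yn‑2‑yl methanesulfonate; 6 2,2‑dimethoxyacetaldehyde (commercial aqueous solution, extracted, dried and distilled before use)
Product: 7 (2S,3S)‑1,1‑dimethoxy‑3‑methylpent‑4‑yn‑2‑ol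
Conditions: Pd(OAc)2 (5 mol %), PPh3 (5 mol %), Et2Zn (3 equiv), THF, −78 → −20 °C
Reagents that add atoms: none
Why: Marshall–Tamaru propargylation: anti‑SN2′ ionisation by Pd(0), transmetalation to a configurationally defined allenylzinc and cyclic SE2′ addition give the anti homopropargylic alcohol, setting C4 (net inversion of the mesylate carbon) and C5 (anti, chair‑like transition state) under reagent control.

Step 4
Reactants: 7 (2S,3S)‑1,1‑dimethoxy‑3‑methylpent‑4‑yn‑2‑ol
Product: 8 tert‑butyl{[(2S,3S)‑1,1‑dimethoxy‑3‑methylpent‑4‑yn‑2‑yl]oxy}dimethylsilane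
Conditions: TBSCl, imidazole, DMF, rt → 40 °C
Reagents that add atoms: TBSCl CC(C)(C)[Si](C)(C)Cl
Why: Standard silylation of the secondary alcohol; the C5 silyl ether later acts as the non‑chelating Felkin control element.

Step 5
Reactants: 8 alkyne TBS ether; 3 bis‑silyl lactone
Product: 9 α′‑hydroxy ynone (C1 ketone, C2≡C3; in equilibrium with its C1/C8 lactol)
Conditions: 8, n‑BuLi, THF, −78 °C; add to 3 pre‑treated with LiHMDS (1 equiv), −78 → −40 °C; AcOH quench at −78 °C
Reagents that add atoms: none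
Why: Acyl substitution of a γ‑lactone by a lithium acetylide stops after one addition because the tetrahedral lactol alkoxide survives until the cold quench; it forms C1–C2 and releases the C8 hydroxyl.

Step 6
Reactants: 9 α′‑hydroxy ynone
Product: 11 3(2H)‑furanone with C7‑OTES, C8‑OTES, C5‑OTBS, C9‑OTBS and the C6 dimethyl acetal, via furanone alcohol 10 (not isolated)
Conditions: Ph3PAuNTf2 (3 mol %), CH2Cl2, rt; then imidazole, DMAP (cat.), TESCl, 0 °C → rt
Reagents that add atoms: TESCl CC[Si](Cl)(CC)CC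
Why: Gold(I)‑catalysed 5‑endo‑dig cycloisomerisation of the α′‑hydroxy ynone (C10–OH adds to C3; the lactol tautomer collapses to the same product) gives the 3(2H)‑furanone, C9‑OTBS blocking the 6‑endo mode, and the freed C8–OH is silylated in the same flask.

Step 7
Reactants: 11 tetrasilylated furanone acetal
Product: 12 C7 aldehyde (α‑OTES at C8)
Conditions: (COCl)2, DMSO, CH2Cl2, −78 → −40 °C; Et3N, −78 → 0 °C
Reagents that add atoms: none
Why: Swern oxidation converts primary triethylsilyl ethers directly into aldehydes (oxidative desilylation) while secondary TES and TBS ethers are inert.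

Step 8
Reactants: 12 C7 aldehyde; 13 methyl propiolate
Product: 14 Baylis–Hillman‑type alcohol (C7 carbinol bearing the C11(=CH2)CO2Me unit; C7 epimer mixture)
Conditions: 13, DIBAL‑H, NMO, THF, 0 °C; then 12, 0 °C → rt
Reagents that add atoms: none
Why: Vinylalumination (a Morita–Baylis–Hillman surrogate): hydroalumination of the propiolate gives the α‑(methoxycarbonyl)vinylalane, which adds to the hindered aldehyde without base; the C7 carbinol configuration is irrelevant because it is erased in step 9.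

Step 9
Reactants: 14 Baylis–Hillman‑type alcohol
Product: 15 methyl (Z)‑2‑(bromomethyl)enoate (C7=C11, C8 cis to CH2Br), C6 dimethyl acetal
Conditions: NBS, Me2S (reagent pre‑formed), CH2Cl2, 0 °C → rt
Reagents that add atoms: NBS O=C1CCC(=O)N1Br
Why: Corey–Kim‑type allylic bromination of a Baylis–Hillman alcohol proceeds by SN2′ attack of bromide on the alkoxysulfonium salt and gives the thermodynamically preferred (Z)‑2‑(bromomethyl)enoate.

Step 10
Reactants: 15 bromo enoate acetal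
Product: 16 bromo enoate C6 aldehyde (α‑OTBS at C5)
Conditions: Me2BBr, CH2Cl2, −78 °C; then aq. NaHCO3, THF
Reagents that add atoms: water O
Why: Dimethylboron bromide cleaves dimethyl acetals at −78 °C (ionisation to the α‑bromo ether, hydrolysed on work‑up), a temperature at which the silyl ethers, the allylic bromide and the ester survive.

Step 11
Reactants: 16 bromo enoate aldehyde
Product: 18 8‑epi macrocyclic α‑methylene‑γ‑lactone (5,9‑bis‑OTBS, 8‑OTES), via hydroxy ester 17 (not isolated)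
Conditions: CrCl2 (10 equiv), THF–DMF, 2 mM, slow addition of 16, rt; aq. NH4Cl work‑up
Reagents that add atoms: none
Why: Key step, a Nozaki–Hiyama (Barbier‑type) allylation run as the ring closure: Cr(II) turns the electrophilic 2‑(bromomethyl)enoate into a 2‑(methoxycarbonyl)allylchromium(III), an ester homoenolate (β‑carbanion) equivalent, so that C7 attacks the equally electrophilic C6 aldehyde carbon through a closed chair in which the (Z)‑allyl unit with axial C8 gives the syn adduct (hence the cis‑fused lactone after in‑situ lactonisation), the aldehyde is attacked Felkin–Anh anti to C5‑OTBS (6R) and the allyl face anti to C8‑OTES with C8–H eclipsing the alkene, which is also the tether side (7S); these three preferences are matched only for the D‑ribo C8 epimer, which is why C8 is inverted afterwards.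

Step 12
Reactants: 18 8‑epi silylated macrolactone
Product: 19 8‑epi alcohol (free C8–OH, 8R; 5,9‑bis‑OTBS)
Conditions: HF·pyridine, pyridine, THF, 0 °C
Reagents that add atoms: none
Why: Fluoride desilylation is far faster for a triethylsilyl than for tert‑butyldimethylsilyl ethers, so buffered HF·pyridine at 0 °C frees only C8–OH.

Step 13
Reactants: 19 8‑epi alcohol; 20 angelic acid
Product: 21 5,9‑bis‑O‑TBS ether of the target (8S angelate)
Conditions: PPh3, DIAD (betaine pre‑formed), 20, toluene, 0 °C → rt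
Reagents that add atoms: none
Why: Mitsunobu esterification: the alkoxyphosphonium of the only free hydroxyl is displaced by angelate with inversion, correcting C8 from R to S and installing the ester in one operation under neutral conditions that do not isomerise the (Z)‑acid.

Step 14
Reactants: 21 bis‑TBS angelate
Product: 22 CNP0206920.1 (target)
Conditions: HF·pyridine, THF, rt → 40 °C
Reagents that add atoms: none
Why: Global fluoride desilylation of the two TBS ethers under mildly acidic conditions that leave the α‑methylene lactone, the furanone and the angelate intact.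

**Compound list**

1 | 2‑C‑methyl‑D‑ribono‑1,4‑lactone, (3R,4R,5R)‑3,4‑dihydroxy‑5‑(hydroxymethyl)‑3‑methyloxolan‑2‑one | O=C1[C@](C)(O)[C@H](O)[C@@H](CO)O1 | starting material
2 | 5‑O‑triethylsilyl‑2‑C‑methyl‑D‑ribono‑1,4‑lactone | O=C1[C@](C)(O)[C@H](O)[C@@H](CO[Si](CC)(CC)CC)O1 | intermediate
3 | 3‑O‑tert‑butyldimethylsilyl‑5‑O‑triethylsilyl‑2‑C‑methyl‑D‑ribono‑1,4‑lactone | O=C1[C@](C)(O)[C@H](O[Si](C)(C)C(C)(C)C)[C@@H](CO[Si](CC)(CC)CC)O1 | intermediate
4 | (R)‑but‑3‑yn‑2‑ol | C[C@@H](O)C#C | starting material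
5 | (R)‑but‑3‑yn‑2‑yl methanesulfonate | C[C@@H](OS(C)(=O)=O)C#C | intermediate
6 | 2,2‑dimethoxyacetaldehyde | COC(OC)C=O | starting material
7 | (2S,3S)‑1,1‑dimethoxy‑3‑methylpent‑4‑yn‑2‑ol (C6 acetal, C5 OH, C4 methyl, C3≡C2) | COC(OC)[C@@H](O)[C@@H](C)C#C | intermediate
8 | tert‑butyl{[(2S,3S)‑1,1‑dimethoxy‑3‑methylpent‑4‑yn‑2‑yl]oxy}dimethylsilane | COC(OC)[C@@H](O[Si](C)(C)C(C)(C)C)[C@@H](C)C#C | intermediate
9 | α′‑hydroxy ynone, open‑chain tautomer of the C1/C8 lactol: C6 acetal, C5 OTBS, C4 Me, C3≡C2, C1=O, C10(OH)Me, C9 OTBS, C8 OH (D‑ribo), C7 OTES | COC(OC)[C@@H](O[Si](C)(C)C(C)(C)C)[C@@H](C)C#CC(=O)[C@](C)(O)[C@H](O[Si](C)(C)C(C)(C)C)[C@H](O)CO[Si](CC)(CC)CC | intermediate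
10 | 2,5‑disubstituted 2‑methylfuran‑3(2H)‑one with free C8–OH (C7 OTES, C9 OTBS, C5 OTBS, C6 acetal) | COC(OC)[C@@H](O[Si](C)(C)C(C)(C)C)[C@@H](C)C1=CC(=O)[C@](C)(O1)[C@H](O[Si](C)(C)C(C)(C)C)[C@H](O)CO[Si](CC)(CC)CC | intermediate
11 | furanone as 10 with C8 OTES | COC(OC)[C@@H](O[Si](C)(C)C(C)(C)C)[C@@H](C)C1=CC(=O)[C@](C)(O1)[C@H](O[Si](C)(C)C(C)(C)C)[C@H](O[Si](CC)(CC)CC)CO[Si](CC)(CC)CC | intermediate
12 | furanone C7 aldehyde (C8 OTES, C9 OTBS, C5 OTBS, C6 acetal) | COC(OC)[C@@H](O[Si](C)(C)C(C)(C)C)[C@@H](C)C1=CC(=O)[C@](C)(O1)[C@H](O[Si](C)(C)C(C)(C)C)[C@H](O[Si](CC)(CC)CC)C=O | intermediate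
13 | methyl propiolate | C#CC(=O)OC | starting material
14 | Baylis–Hillman‑type alcohol, methyl 2‑methylene‑3‑hydroxy ester at C7 (C7 epimers) | COC(OC)[C@@H](O[Si](C)(C)C(C)(C)C)[C@@H](C)C1=CC(=O)[C@](C)(O1)[C@H](O[Si](C)(C)C(C)(C)C)[C@H](O[Si](CC)(CC)CC)C(O)C(=C)C(=O)OC | intermediate
15 | methyl (Z)‑2‑(bromomethyl)enoate (C7=C11), C6 dimethyl acetal | COC(OC)[C@@H](O[Si](C)(C)C(C)(C)C)[C@@H](C)C1=CC(=O)[C@](C)(O1)[C@H](O[Si](C)(C)C(C)(C)C)[C@H](O[Si](CC)(CC)CC)/C=C(\CBr)C(=O)OC | intermediate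
16 | methyl (Z)‑2‑(bromomethyl)enoate, C6 aldehyde | O=C[C@@H](O[Si](C)(C)C(C)(C)C)[C@@H](C)C1=CC(=O)[C@](C)(O1)[C@H](O[Si](C)(C)C(C)(C)C)[C@H](O[Si](CC)(CC)CC)/C=C(\CBr)C(=O)OC | intermediate
17 | ring‑closed hydroxy ester (C6 OH, C7 bearing the methyl acrylate unit) | C=C(C(=O)OC)[C@H]1[C@@H](O)[C@@H](O[Si](C)(C)C(C)(C)C)[C@@H](C)C2=CC(=O)[C@](C)(O2)[C@H](O[Si](C)(C)C(C)(C)C)[C@@H]1O[Si](CC)(CC)CC | intermediate
18 | 8‑epi macrocyclic α‑methylene‑γ‑lactone, 5,9‑bis‑OTBS, 8‑OTES (stereocentres as in 22 except C8) | C=C1C(=O)O[C@H]2[C@@H](O[Si](C)(C)C(C)(C)C)[C@@H](C)C3=CC(=O)[C@](C)(O3)[C@H](O[Si](C)(C)C(C)(C)C)[C@H](O[Si](CC)(CC)CC)[C@@H]12 | intermediate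
19 | 8‑epi alcohol, 5,9‑bis‑OTBS, free C8–OH | C=C1C(=O)O[C@H]2[C@@H](O[Si](C)(C)C(C)(C)C)[C@@H](C)C3=CC(=O)[C@](C)(O3)[C@H](O[Si](C)(C)C(C)(C)C)[C@H](O)[C@@H]12 | intermediate
20 | angelic acid, (Z)‑2‑methylbut‑2‑enoic acid | C/C=C(/C)C(=O)O | starting material
21 | 5,9‑bis‑O‑TBS ether of the target | C=C1C(=O)O[C@H]2[C@@H](O[Si](C)(C)C(C)(C)C)[C@@H](C)C3=CC(=O)[C@](C)(O3)[C@H](O[Si](C)(C)C(C)(C)C)[C@@H](OC(=O)/C(C)=C\C)[C@@H]12 | intermediate
22 | CNP0206920.1, (4R,5S,6R,7S,8S,9R,10R)‑8‑angeloyloxy‑5,9‑dihydroxy‑1‑oxo‑3,10‑epoxygermacra‑2,11(13)‑dien‑12,6‑olide | C=C1C(=O)O[C@H]2[C@@H](O)[C@@H](C)C3=CC(=O)[C@](C)(O3)[C@H](O)[C@@H](OC(=O)/C(C)=C\C)[C@@H]12 | target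

**Step count and risks**

Total: 14 steps. Longest linear sequence: 13 steps (4 → 5 → 7 → 8 → 9 → 11 → 12 → 14 → 15 → 16 → 18 → 19 → 21 → 22); from lactone 1 it is 11 steps.

Steps most likely to fail:

1. Step 11 (ring‑closing umpolung allylation). Oligomerisation, or a diastereomer ratio set by macrocyclic strain instead of the acyclic models, can lower the yield of 18. Fallback, from 15 back to 18: Pd‑catalysed borylation of 15 (B2pin2, Pd2(dba)3, DMSO, 50 °C) gives the isolable allyl pinacolboronate acetal F1 with the same alkene geometry. Acetal cleavage with Me2BBr at −78 °C gives the allylboronate aldehyde F2. On warming in toluene (cat. Sc(OTf)3 if needed) F2 undergoes a metal‑free intramolecular allylboration through a closed Zimmerman–Traxler chair; aqueous work‑up gives hydroxy ester 17, which lactonises to 18.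

2. Step 13 (Mitsunobu on the hindered macrocyclic C8–OH). SN2 displacement inside a medium ring may be slow or give elimination. Fallback, from 19 back to 21: Dess–Martin oxidation gives the C8 ketone F3. Hydride delivery from the less hindered outer face (L‑Selectride, THF, −78 °C) gives the (8S)‑alcohol F4; the wrong epimer is recycled through F3. F4 is acylated with retention by the mixed anhydride of 20 (2,4,6‑trichlorobenzoyl chloride, Et3N, then DMAP, toluene) to give 21.

3. Step 5 (acetylide addition to the hindered α‑alkoxido lactone). Fallback, from 3 back to 9: the lactone is first opened with Me2AlCl/MeNHOMe·HCl (CH2Cl2, 0 °C → rt) to the Weinreb amide diol F5. Excess lithium acetylide of 8 (THF, −78 → 0 °C) adds once to the amide through its stable chelate and gives 9 on acidic quench.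

**Further compounds**

F1 | step 11 | allyl pinacolboronate acetal (Bpin in place of Br in 15) | COC(OC)[C@@H](O[Si](C)(C)C(C)(C)C)[C@@H](C)C1=CC(=O)[C@](C)(O1)[C@H](O[Si](C)(C)C(C)(C)C)[C@H](O[Si](CC)(CC)CC)/C=C(\CB1OC(C)(C)C(C)(C)O1)C(=O)OC
F2 | step 11 | allyl pinacolboronate C6 aldehyde | O=C[C@@H](O[Si](C)(C)C(C)(C)C)[C@@H](C)C1=CC(=O)[C@](C)(O1)[C@H](O[Si](C)(C)C(C)(C)C)[C@H](O[Si](CC)(CC)CC)/C=C(\CB1OC(C)(C)C(C)(C)O1)C(=O)OC
F3 | step 13 | C8 ketone of the 5,9‑bis‑OTBS macrolactone | C=C1C(=O)O[C@H]2[C@@H](O[Si](C)(C)C(C)(C)C)[C@@H](C)C3=CC(=O)[C@](C)(O3)[C@H](O[Si](C)(C)C(C)(C)C)C(=O)[C@@H]12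
F4 | step 13 | (8S)‑alcohol, 5,9‑bis‑OTBS (natural C8 configuration) | C=C1C(=O)O[C@H]2[C@@H](O[Si](C)(C)C(C)(C)C)[C@@H](C)C3=CC(=O)[C@](C)(O3)[C@H](O[Si](C)(C)C(C)(C)C)[C@@H](O)[C@@H]12
F5 | step 5 | Weinreb amide diol from lactone 3 | CON(C)C(=O)[C@](C)(O)[C@H](O[Si](C)(C)C(C)(C)C)[C@H](O)CO[Si](CC)(CC)CC
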